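- Epsilon ends with more substrate than eta, 45.2% against 0%, and the two runs differ in their partner charge.

all flasks: substrate 0.20 M

| flask | partner | remark | time |
|---|---|---|---|
| epsilon | 0.57 equiv | run made earlier |  |
| eta | 1.3 equiv | run made earlier |  |
| teal | 0.900 equiv |  | 20 d |
| blue | 1.40 equiv |  | 20 d |

- epsilon (time / d: substrate / %, target / %, isomer of the product / %): 1.67: 42.8, 43.0, 14.6; 5.00: 42.9, 21.5, 34.7; 10.0: 42.6, 15.1, 40.8; 15.0: 43.7, 14.7, 41.6; 20.0: 45.2, 13.2, 43.4
- eta (time / d: substrate / %, target / %, isomer of the product / %): 1.67: 0, 70.8, 30.9; 5.00: 1.2, 36.8, 60.5; 10.0: 1.1, 26.1, 74.7; 15.0: 0.6, 24.6, 74.8; 20.0: 0, 24.0, 76.6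

(scatter of a reading: 1 percentage point)

- candidate steps: substrate + partner + target -> 2 target; substrate + partner -> target; target <-> isomer of the product

* which of these there is most of at the end, counted by the substrate in it, teal (substrate / isomer of the product / target)
* which of these there is most of at the end, counted by the substrate in it, blue (substrate / isomer of the product / target)
* amount of the one of these that there is most of at the end, in percent of the substrate charged, teal
* amount of the one of these that there is most of at the end, in percent of the substrate charged, blue

- Partner is the first setting. By hand, one partner should turn one substrate into one product. Epsilon's target and isomer of the product add up to 56.6% on a charge of 0.57 equiv, which fits.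
- Epsilon's end isomer over its partner gives 0.761. I call this g, the isomer yield per equivalent of partner used.
- Eta tests g from a different flask. There, isomer over total product at the end is 0.761.
- Teal has less partner than eta and stays below one equivalent, so I take partner as its limiting reagent. My reckoning for teal is g times 0.900 equiv, which is 68.5% isomer.
- Blue has more partner than eta, and eta ended with 0% substrate. By hand the extra partner adds no product, so I expect blue to sit at eta's reading, 76.6%.
- Time is the second setting. By hand, a longer run helps while the split still moves. Eta's isomer moves by 1.8 percentage points between 15.0 d and 20.0 d, against a scatter of 1 point. Teal and blue stop at 20 d, the same time as eta's last reading.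
- The forecast names isomer of the product for teal at 68.5% and isomer of the product for blue at 76%. Its ground is this: “Both runs end at the same split”. For teal it matches my reckoning, and for blue it lies slightly below my reading of eta.
- The flasks give isomer of the product at 68.0% in teal and isomer of the product at 75.5% in blue.

    substrate + partner + target → 2 target (k = 0.360 L² mol⁻² min⁻¹)
    substrate + partner → target (k = 4.90 × 10⁻⁵ L mol⁻¹ min⁻¹)
    target ⇌ isomer of the product (K = 3.10, k = 1.90 × 10⁻⁴ min⁻¹)

- In teal, isomer stands at 68.0% rather than 89.5% because of the way back to target. So g is a share under thermodynamic control: in teal the relaxation half-life of target and isomer, 1.92 d, is shorter than the run of 20 d. Teal's 68.0% stands against g's 68.5%. A neighbour flask is teal with 0.360 equiv of partner, where g gives 27.4%; it ends with 27.2% isomer beside 64.0% substrate.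

(The data come from a simulation for an exercise; the scatter is artificial.)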